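# Proposed synthesis of CNP0342687.1 by a Prins closure of ring B with hydration at C11

## Analysis of the target

- The target is a honokiol-type biaryl (3',5-diallylbiphenyl-2,4'-diol) whose 2-oxygen is bound to a tertiary carbon of a trans-decalin.
- Numbering used here: ring A is C1–C5 plus C10, ring B is C5–C10, and C11 is the carbinol carbon of the 2-hydroxypropan-2-yl group on C7. The face of the C10 methyl group is called β.
- There are four stereocentres. C10 is quaternary with an axial β-methyl group. C5 carries an α-hydrogen, so the ring fusion is trans. C7 carries its side chain β and equatorial. C3 carries an equatorial β-methyl group and an axial α-aryloxy group.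
- C5 and C10 are adjacent and C7 is 1,3 to C5. C3 is remote from all three and can only be controlled through the locked chair of ring A.
- Sensitive groups: two allylarenes (double-bond migration; no hydrogenation or peracid once they are present), a free phenol, and two tertiary C–O bonds (the C3 ether and the C11 alcohol) that ionise in strong acid.
- The hard points are the crowded tertiary alkyl aryl ether next to the biaryl axis, the need to tell the C3 and C11 tertiary oxygens apart, and the quaternary C10.
- The strategy rests on the C7–C11(OH)Me2 unit next to C8, the hydroxyisopropyl pattern of terpineol and p-menthane-3,8-diol. A C7=C11 prenyl alkene hanging from C5 (through C6) and a C8 aldehyde hanging from C10 (through C9) can join at C7–C8 to close ring B while C11 takes up its oxygen.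

## Retrosynthetic reasoning

**Last step.** Target 26 is traced to its C11 triethylsilyl ether 25. The silyl group is the only protecting group of the endgame and leaves under non-acidic fluoride conditions, so neither the tertiary ether nor the allyl groups are put at risk at the end.

**Allyl group on the ether ring.** The aryl–CH2 bond para to the ether oxygen of 25 is cut, giving aryl chloride 24. The allyl group is introduced late because it would not survive the oxidative preparation of an iodonium salt. A chloride is used because it stays inert while a bromide on the same ring is coupled first. The forward reaction has to couple an electron-rich aryl chloride with an allyl nucleophile without moving either double bond.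

**Biaryl bond.** The aryl–aryl bond of 24 is cut to aryl bromide 21 and boronate 23, which comes from bromophenol 22. This is the convergent cut: the second ring arrives with its allyl group and free phenol in place. The forward coupling must react at C–Br and leave C–Cl.

**Ether bond.** The O–C(aryl) bond of 21 is cut, leading to tertiary alcohol 16 and iodonium salt 20, itself made from 17 and 18. The cut is made on the aryl side because C3 is tertiary: any substitution at C3 would go through a cation, lose the C3 configuration and eliminate. Aryl transfer to the alkoxide never touches the C3–O bond, so the configuration set earlier is kept.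

**C3 methyl group.** The C3–CH3 bond of 16 is traced through spiro-epoxide 15 to ketone 14.
- A sulfur ylide adds reversibly to the rigid trans-decalone and should end with the new C–C bond equatorial. Hydride opening then turns the epoxide CH2 into the equatorial methyl group below an axial oxygen.
- This is not done on the monocyclic ketone 9. Its ring can flip between a chair with axial methyl and equatorial arms and one with equatorial methyl and axial arms, which are close in energy, so no facial preference could be relied on.
- 14 comes from hydroxy ketone 13 by silylation of the C11 oxygen. Because C3 is still a carbonyl group at that point, the two tertiary oxygens never have to be distinguished as alcohols.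

**C8 oxygen.** 13 is traced through thionocarbonate 12 to keto diol 11. The C8 hydroxyl is the by-product of the ring closure. It is removed by radical deoxygenation directly afterwards, when the molecule holds only a ketone and a tertiary alcohol and no aryl halide or allyl group.

**Key disconnection.** In 11 the C7–C8 bond and the C11–O bond are cut, giving keto aldehyde 10, which is released from enol ether 9 in the same flask. This cut removes ring B and two stereocentres at once and leaves a ring A that already holds C5 and C10. The forward reaction must close a six-membered ring through a chair and end with hydration at C11 and not with proton loss.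

**One-carbon homologation.** 9 is traced through 8 to aldehyde 7. The C8–C9 double bond of the enol ether comes from a Wittig reaction on the formyl group at C10. The C3 ketone stays masked as a silyl enol ether until the aldehyde has been converted.

**Ring A.** The C1–C10 and C4–C5 bonds of 7 are cut in a Diels–Alder sense to dienal 4 and silyloxydiene 6. The E geometry of 4 sets the trans relation of the two arms, and a chiral Lewis acid sets the absolute configuration of C5 and C10 together. The silyloxy group places the C3 oxygen 1,4 to C10.

**Starting materials.** The C2=C3 double bond of 4 is cut to aldehyde 3, made from alcohol 1, and ylide 2. Diene 6 comes from enone 5 by O-silylation.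

## Alternatives that were turned down

**Alternative 1:** The C9–C10 bond is cut and ring A is taken back to an aromatic ring.
- Forward key step: a phenolate, made with a strong alkoxide base, is alkylated through its para carbon by a primary halide at the end of a tether on C5. This closes ring B, creates the quaternary C10 and gives the cross-conjugated dienone A1.
- For it: A1 reaches the bicyclic carbon skeleton with the C3 oxygen in place in fewer steps than a cycloaddition followed by a ring closure. On step count to the skeleton it is the stronger plan.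
- Against it: the tether on C5 is flanked by C10, which is para to the oxygen but already carries the methyl group, and by C4, which is ortho to the oxygen and unsubstituted. Closure onto C4 also forms a six-membered ring and ends in a re-aromatised phenol, so it should compete with the hindered para attack.
- C10 would be set only by 1,4-induction from C7. A1 then needs reduction of two C=C bonds with control of C5 before the C3 chemistry can begin.
- The chosen route sets C5 and C10 together from alkene geometry in a concerted cycloaddition and has no regiochemical choice in its ring closure.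

**Alternative 2:** The C8–C9 bond is made by one-carbon ring expansion of a five-membered ring.
- Forward key step: a tin hydride radical chain turns a bromomethyl β-keto ester into a primary radical. This adds to the ketone carbonyl, and the resulting alkoxy radical opens toward the ester-stabilised radical to give the ring-expanded keto ester A2.
- For it: bicyclic ketones with an angular methyl group are available enantiopure by well-known annulation chemistry, so C5 and C10 would be as secure as in the chosen route. The ester at C7 can be equilibrated to the equatorial position and turned into the carbinol.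
- Against it: A2 carries a C9 ketone that the target does not have. It sits next to the quaternary C10, and its removal needs forcing conditions. The sequence to the radical precursor and the later functional-group changes make the route long.
- C7 is set only by hydrogen-atom transfer and later epimerisation.
- The chosen route delivers C7 with its carbinol carbon at the right oxidation level, and its one superfluous oxygen (C8) leaves by a standard two-step deoxygenation.

**Alternative 3:** The C3–C4 bond of ring A is cut, with the ether oxygen already bound to the arene as an aryl enol ether.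
- Forward key step: a catalytic strong Brønsted acid protonates the enol ether. The aryloxy-stabilised C3 cation is attacked by an exocyclic methylene carbon (C4) on ring B, and proton loss gives the C5=C6 alkene of A3.
- For it: this is the only plan that makes the crowded tertiary alkyl aryl ether during C–C bond formation. It avoids the O-arylation of a hindered tertiary alcohol, which is the weakest step of the chosen route. On that bond it is clearly stronger.
- Against it: the C3 configuration depends on whether aryloxy or methyl takes the axial position in the closing chair, and the two differ little. An aryloxy carbenium ion is weakly stabilised and can lose the phenol.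
- The C5=C6 alkene of A3 must then be saturated from the α face in the presence of an aryl bromide and chloride to set the trans fusion.
- The chosen route sets C3 on a locked trans-decalone under thermodynamic control and C5 from alkene geometry, and it accepts the arylation risk in return.

Key step: step 6

Assumption: the facial sense of the oxazaborolidinium catalyst in step 3 is taken from the formyl C–H···O binding model for α-substituted enals, under which the (R)-configured catalyst leaves the Cα si face of 4 open; if the sense proves opposite, the (S)-catalyst is used.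

Assumption: the Prins product 11 is written as the 8α (equatorial) carbinol; its C8 epimer, if formed, passes through steps 7 and 8 in the same way because C8 becomes CH2.

## Route

Step 1
Reactants: 1 4-methylpent-3-en-1-ol; 2 2-(triphenylphosphoranylidene)propanal
Product: 4 (E)-2,6-dimethylhepta-2,5-dienal, via 4-methylpent-3-enal 3 (not isolated)
Conditions: Dess–Martin periodinane, CH2Cl2, 0 °C → rt; filter through SiO2; then 2, CH2Cl2, 40 °C
Reagents that add atoms: none
Why: Dess–Martin oxidation gives the β,γ-unsaturated aldehyde 3 without base, and trapping its solution at once in a Wittig olefination with the stabilised ylide 2 avoids isolation and conjugation of 3. Stabilised ylides give the E-trisubstituted enal, and this geometry later fixes the trans relation of the two ring A arms.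

Step 2
Reactants: 5 but-3-en-2-one
Product: 6 2-(triisopropylsilyloxy)buta-1,3-diene
Conditions: i-Pr3SiOTf, Et3N, Et2O, 0 °C → rt
Reagents that add atoms: triisopropylsilyl trifluoromethanesulfonate, CC(C)[Si](C(C)C)(C(C)C)OS(=O)(=O)C(F)(F)F
Why: O-silylation of an enone with a silyl triflate and an amine base is the standard route to 2-silyloxydienes. The triisopropylsilyl enol ether is chosen over the trimethylsilyl analogue because it should survive the strongly acidic catalyst of step 3.

Step 3
Reactants: 4 (E)-2,6-dimethylhepta-2,5-dienal; 6 2-(triisopropylsilyloxy)buta-1,3-diene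
Product: 7 (1S,6S)-1-methyl-6-(3-methylbut-2-en-1-yl)-4-(triisopropylsilyloxy)cyclohex-3-ene-1-carbaldehyde
Conditions: (R)-3,3-diphenyl-1-(2-methylphenyl)tetrahydro-1H,3H-pyrrolo[1,2-c][1,3,2]oxazaborole (20 mol %), HNTf2 (18 mol %), CH2Cl2, −78 → −40 °C; Et3N quench
Reagents that add atoms: none
Why: This is an enantioselective Diels–Alder reaction of an α-substituted enal under chiral oxazaborolidinium catalysis; the 2-silyloxy group directs the "para" orientation, which puts the C3 oxygen 1,4 to C10. Suprafacial addition to the E-alkene places the formyl and prenyl groups trans, so C5 and C10 are set together, and the catalyst shields the Cα re face of the s-trans enal so that the diene should add to the si face.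

Step 4
Reactants: 7 (1S,6S)-1-methyl-6-(3-methylbut-2-en-1-yl)-4-(triisopropylsilyloxy)cyclohex-3-ene-1-carbaldehyde
Product: 8 triisopropyl{[(4S,5S)-4-(2-methoxyethenyl)-4-methyl-5-(3-methylbut-2-en-1-yl)cyclohex-1-en-1-yl]oxy}silane (E/Z mixture at the enol ether)
Conditions: Ph3P(CH2OMe)Cl, KN(SiMe3)2, THF, 0 °C; then 7, 0 °C → rt
Reagents that add atoms: (methoxymethyl)triphenylphosphonium chloride, COC[P+](c1ccccc1)(c1ccccc1)c1ccccc1.[Cl-]
Why: Wittig methoxymethylenation is a standard one-carbon homologation and works on non-enolisable neopentyl aldehydes. The silyl enol ether is stable to the ylide, C10 has no α-hydrogen to lose, and the enol ether geometry is irrelevant because both isomers hydrolyse to the same aldehyde.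

Step 5
Reactants: 8 triisopropyl{[(4S,5S)-4-(2-methoxyethenyl)-4-methyl-5-(3-methylbut-2-en-1-yl)cyclohex-1-en-1-yl]oxy}silane
Product: 9 (3S,4S)-4-(2-methoxyethenyl)-4-methyl-3-(3-methylbut-2-en-1-yl)cyclohexan-1-one
Conditions: Bu4NF, AcOH, THF, 0 °C
Reagents that add atoms: none
Why: Fluoride cleaves the Si–O bond of the silyl enol ether and acetic acid protonates the enolate to the ketone, while the methyl enol ether is inert to fluoride. Releasing the C3 ketone before any acid is applied ensures that no silyl enol ether remains to compete as a carbon nucleophile in step 6.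

Step 6
Reactants: 9 (3S,4S)-4-(2-methoxyethenyl)-4-methyl-3-(3-methylbut-2-en-1-yl)cyclohexan-1-one
Product: 11 (4aR,6S,7S,8aS)-6-hydroxy-7-(2-hydroxypropan-2-yl)-4a-methyloctahydronaphthalen-2(1H)-one, via keto aldehyde 10 (not isolated)
Conditions: 5% aq. H2SO4, THF, rt → 40 °C
Reagents that add atoms: water, O
Why: The acid first hydrolyses the methyl enol ether of 9 to the aldehyde 10; the protonated C8 carbonyl is then attacked by C7 of the trisubstituted C7=C11 alkene, which forms C7–C8 and closes ring B, and the tertiary C11 cation is captured by water to form C11–O, the closest known reaction being the aqueous-acid Prins cyclisation of citronellal to p-menthane-3,8-diol. Ring B closes in a 6-exo mode through a chair transition state in which C8 and C7 become ring atoms while the carbonyl oxygen and C11 stay outside the ring. Only the ring A conformer with both arms equatorial can reach this transition state, and since C5 and C10 were fixed trans in step 3 the ring fusion can only be trans. C7 is set by the chair: the alkene carbon C11 lies equatorial, so H-7 becomes axial (α) and the hydroxyisopropyl group β-equatorial. C8 is set by the orientation of the carbonyl oxygen, expected mainly equatorial (8α) because an axial oxygen would be 1,3-diaxial to the C10 methyl group; this centre is not needed, since C8 becomes CH2 in step 8 and either epimer serves. The step needs chemoselectivity for the aldehyde over the C3 ketone, which the higher electrophilicity of the aldehyde and the absence of a six-membered chair path from the ketone to the alkene should secure. It also needs hydration and not proton loss at C11, which the aqueous medium secures because an isopropenyl by-product is re-protonated to the same tertiary cation.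

Step 7
Reactants: 11 (4aR,6S,7S,8aS)-6-hydroxy-7-(2-hydroxypropan-2-yl)-4a-methyloctahydronaphthalen-2(1H)-one
Product: 12 O-[(2S,3S,4aS,8aR)-3-(2-hydroxypropan-2-yl)-8a-methyl-6-oxodecahydronaphthalen-2-yl] O-phenyl carbonothioate (the C8 thionocarbonate of 11)
Conditions: PhOC(S)Cl, pyridine, 4-(dimethylamino)pyridine (cat.), CH2Cl2, 0 °C → rt
Reagents that add atoms: O-phenyl chlorothionoformate, S=C(Cl)Oc1ccccc1
Why: Thioacylation of an alcohol with an aryl chlorothionoformate is the first half of the Barton–McCombie deoxygenation. Only the secondary C8 hydroxyl should react, since the tertiary C11 hydroxyl and the ketone are inert under these conditions.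

Step 8
Reactants: 12 O-[(2S,3S,4aS,8aR)-3-(2-hydroxypropan-2-yl)-8a-methyl-6-oxodecahydronaphthalen-2-yl] O-phenyl carbonothioate
Product: 13 (4aS,7R,8aS)-7-(2-hydroxypropan-2-yl)-4a-methyloctahydronaphthalen-2(1H)-one
Conditions: Bu3SnH, azobisisobutyronitrile (cat.), toluene, 90 °C
Reagents that add atoms: none
Why: In this Barton–McCombie radical deoxygenation the stannyl radical adds to C=S, the C8–O bond fragments to a secondary radical, and this abstracts hydrogen from Bu3SnH. C8 becomes CH2, which erases its configuration, and no aryl halide or allyl group is yet present to interfere with the radical chain.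

Step 9
Reactants: 13 (4aS,7R,8aS)-7-(2-hydroxypropan-2-yl)-4a-methyloctahydronaphthalen-2(1H)-one
Product: 14 (4aS,7R,8aS)-4a-methyl-7-{2-[(triethylsilyl)oxy]propan-2-yl}octahydronaphthalen-2(1H)-one
Conditions: Et3SiOTf, 2,6-lutidine, CH2Cl2, −78 °C
Reagents that add atoms: triethylsilyl trifluoromethanesulfonate, CC[Si](CC)(CC)OS(=O)(=O)C(F)(F)F
Why: A silyl triflate with a hindered pyridine base silylates tertiary alcohols at low temperature, where the ketone is not enolised. The C11 oxygen is protected while C3 is still a carbonyl group, so the two tertiary oxygens of the target are differentiated by timing.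

Step 10
Reactants: 14 (4aS,7R,8aS)-4a-methyl-7-{2-[(triethylsilyl)oxy]propan-2-yl}octahydronaphthalen-2(1H)-one
Product: 15 (2R,4a'S,7'R,8a'S)-4a'-methyl-7'-{2-[(triethylsilyl)oxy]propan-2-yl}octahydro-1'H-spiro[oxirane-2,2'-naphthalene]
Conditions: Me3S(O)I, NaH, DMSO, rt → 50 °C
Reagents that add atoms: trimethylsulfoxonium iodide, C[S+](C)(C)=O.[I-]
Why: In the Corey–Chaykovsky epoxidation, dimethylsulfoxonium methylide adds reversibly and ends with the new C–C bond equatorial on a conformationally locked cyclohexanone, as known for 3-keto-5α-steroids with the same ring A/B array. C3 is thereby set with CH2 β-equatorial and oxygen α-axial.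

Step 11
Reactants: 15 (2R,4a'S,7'R,8a'S)-4a'-methyl-7'-{2-[(triethylsilyl)oxy]propan-2-yl}octahydro-1'H-spiro[oxirane-2,2'-naphthalene]
Product: 16 (2R,4aS,7R,8aS)-2,4a-dimethyl-7-{2-[(triethylsilyl)oxy]propan-2-yl}decahydronaphthalen-2-ol
Conditions: LiAlH4, THF, 0 °C → rt
Reagents that add atoms: none
Why: Hydride opens the epoxide by SN2 attack at the unsubstituted CH2 carbon, which becomes the equatorial C3 methyl group. The C3–O bond is not touched, so the axial tertiary alcohol keeps the configuration set in step 10, and the silyl ether is stable to LiAlH4.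

Step 12
Reactants: 17 2-bromo-4-chloro-1-iodobenzene; 18 1,3,5-trimethoxybenzene
Product: 20 (2-bromo-4-chlorophenyl)(2,4,6-trimethoxyphenyl)iodonium 4-methylbenzenesulfonate, via [hydroxy(tosyloxy)iodo]arene 19 (not isolated)
Conditions: 3-chloroperbenzoic acid, TsOH·H2O, MeCN, 77 °C; then 18, 77 °C
Reagents that add atoms: 4-methylbenzenesulfonic acid monohydrate, Cc1ccc(cc1)S(=O)(=O)O.O
Why: One-pot oxidation of an aryl iodide to the [hydroxy(tosyloxy)iodo]arene, followed by electrophilic substitution of 1,3,5-trimethoxybenzene, is the standard entry to aryl(2,4,6-trimethoxyphenyl)iodonium tosylates. The trimethoxyphenyl group serves as the ligand that is not transferred.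

Step 13
Reactants: 16 (2R,4aS,7R,8aS)-2,4a-dimethyl-7-{2-[(triethylsilyl)oxy]propan-2-yl}decahydronaphthalen-2-ol; 20 (2-bromo-4-chlorophenyl)(2,4,6-trimethoxyphenyl)iodonium 4-methylbenzenesulfonate
Product: 21 2-bromo-4-chloro-1-{[(2R,4aS,7R,8aS)-2,4a-dimethyl-7-{2-[(triethylsilyl)oxy]propan-2-yl}decahydronaphthalen-2-yl]oxy}benzene
Conditions: NaN(SiMe3)2, toluene, 0 °C; then 20, rt
Reagents that add atoms: none
Why: This is a metal-free O-arylation of a tertiary alkoxide with a diaryliodonium salt by ligand coupling at iodine. The electron-poorer, ortho-substituted 2-bromo-4-chlorophenyl group should be transferred in preference to the electron-rich trimethoxyphenyl group, and because the C3–O bond is never broken the C3 configuration is retained.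

Step 14
Reactants: 22 2-allyl-4-bromophenol
Product: 23 2-allyl-4-(4,4,5,5-tetramethyl-1,3,2-dioxaborolan-2-yl)phenol
Conditions: B2pin2, PdCl2[1,1'-bis(diphenylphosphino)ferrocene] (cat.), KOAc, 1,4-dioxane, 85 °C
Reagents that add atoms: bis(pinacolato)diboron, CC1(C)OB(OC1(C)C)B1OC(C)(C)C(C)(C)O1
Why: Miyaura borylation of an aryl bromide is reliable, and the weakly basic acetate conditions tolerate the free phenol and the allyl group.

Step 15
Reactants: 21 2-bromo-4-chloro-1-{[(2R,4aS,7R,8aS)-2,4a-dimethyl-7-{2-[(triethylsilyl)oxy]propan-2-yl}decahydronaphthalen-2-yl]oxy}benzene; 23 2-allyl-4-(4,4,5,5-tetramethyl-1,3,2-dioxaborolan-2-yl)phenol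
Product: 24 3-allyl-5'-chloro-2'-{[(2R,4aS,7R,8aS)-2,4a-dimethyl-7-{2-[(triethylsilyl)oxy]propan-2-yl}decahydronaphthalen-2-yl]oxy}-[1,1'-biphenyl]-4-ol
Conditions: Pd(PPh3)4 (cat.), K2CO3, 1,4-dioxane/H2O, 85 °C
Reagents that add atoms: none
Why: In this Suzuki–Miyaura coupling a triarylphosphine palladium catalyst undergoes oxidative addition at C–Br and not at C–Cl, so the biaryl bond forms ortho to the ether oxygen and the para chloride is kept. The tertiary ether and the tertiary silyl ether are stable to aqueous carbonate.

Step 16
Reactants: 24 3-allyl-5'-chloro-2'-{[(2R,4aS,7R,8aS)-2,4a-dimethyl-7-{2-[(triethylsilyl)oxy]propan-2-yl}decahydronaphthalen-2-yl]oxy}-[1,1'-biphenyl]-4-ol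
Product: 25 3,5'-diallyl-2'-{[(2R,4aS,7R,8aS)-2,4a-dimethyl-7-{2-[(triethylsilyl)oxy]propan-2-yl}decahydronaphthalen-2-yl]oxy}-[1,1'-biphenyl]-4-ol
Conditions: allylB(pin), Pd(OAc)2 (cat.), 2-dicyclohexylphosphino-2',4',6'-triisopropylbiphenyl (XPhos), K3PO4, THF/H2O, 60 °C
Reagents that add atoms: allylboronic acid pinacol ester, C=CCB1OC(C)(C)C(C)(C)O1
Why: In this Suzuki–Miyaura allylation a bulky dialkylbiarylphosphine ligand enables oxidative addition to the electron-rich C–Cl bond. The unsubstituted allyl group can give only one regioisomer, and the mild base and temperature should limit migration of the double bonds.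

Step 17
Reactants: 25 3,5'-diallyl-2'-{[(2R,4aS,7R,8aS)-2,4a-dimethyl-7-{2-[(triethylsilyl)oxy]propan-2-yl}decahydronaphthalen-2-yl]oxy}-[1,1'-biphenyl]-4-ol
Product: 26 3,5'-diallyl-2'-{[(2R,4aS,7R,8aS)-7-(2-hydroxypropan-2-yl)-2,4a-dimethyldecahydronaphthalen-2-yl]oxy}-[1,1'-biphenyl]-4-ol (target)
Conditions: Bu4NF, THF, rt → 45 °C
Reagents that add atoms: none
Why: Fluoride cleaves the tertiary triethylsilyl ether and frees the C11 alcohol. The conditions are not acidic, so the tertiary alkyl aryl ether, the tertiary alcohol and the allyl groups should be untouched.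

## Compound list

1 | 4-methylpent-3-en-1-ol | CC(C)=CCCO | starting material
2 | 2-(triphenylphosphoranylidene)propanal | CC(C=O)=P(c1ccccc1)(c1ccccc1)c1ccccc1 | starting material
3 | 4-methylpent-3-enal | CC(C)=CCC=O | intermediate
4 | (E)-2,6-dimethylhepta-2,5-dienal | O=C/C(C)=C/CC=C(C)C | intermediate
5 | but-3-en-2-one | CC(=O)C=C | starting material
6 | 2-(triisopropylsilyloxy)buta-1,3-diene | C=CC(=C)O[Si](C(C)C)(C(C)C)C(C)C | intermediate
7 | (1S,6S)-1-methyl-6-(3-methylbut-2-en-1-yl)-4-(triisopropylsilyloxy)cyclohex-3-ene-1-carbaldehyde | CC(C)[Si](C(C)C)(C(C)C)OC1=CC[C@](C)(C=O)[C@@H](CC=C(C)C)C1 | intermediate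
8 | triisopropyl{[(4S,5S)-4-(2-methoxyethenyl)-4-methyl-5-(3-methylbut-2-en-1-yl)cyclohex-1-en-1-yl]oxy}silane (E/Z mixture) | CC(C)[Si](C(C)C)(C(C)C)OC1=CC[C@](C)(C=COC)[C@@H](CC=C(C)C)C1 | intermediate
9 | (3S,4S)-4-(2-methoxyethenyl)-4-methyl-3-(3-methylbut-2-en-1-yl)cyclohexan-1-one (E/Z mixture) | O=C1CC[C@](C)(C=COC)[C@@H](CC=C(C)C)C1 | intermediate
10 | 2-[(1R,2S)-1-methyl-2-(3-methylbut-2-en-1-yl)-4-oxocyclohexyl]acetaldehyde | O=C1CC[C@](C)(CC=O)[C@@H](CC=C(C)C)C1 | intermediate
11 | (4aR,6S,7S,8aS)-6-hydroxy-7-(2-hydroxypropan-2-yl)-4a-methyloctahydronaphthalen-2(1H)-one | O=C1CC[C@]2(C)C[C@H](O)[C@@H](C(C)(C)O)C[C@H]2C1 | intermediate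
12 | O-[(2S,3S,4aS,8aR)-3-(2-hydroxypropan-2-yl)-8a-methyl-6-oxodecahydronaphthalen-2-yl] O-phenyl carbonothioate | O=C1CC[C@]2(C)C[C@H](OC(=S)Oc3ccccc3)[C@@H](C(C)(C)O)C[C@H]2C1 | intermediate
13 | (4aS,7R,8aS)-7-(2-hydroxypropan-2-yl)-4a-methyloctahydronaphthalen-2(1H)-one | O=C1CC[C@]2(C)CC[C@@H](C(C)(C)O)C[C@H]2C1 | intermediate
14 | (4aS,7R,8aS)-4a-methyl-7-{2-[(triethylsilyl)oxy]propan-2-yl}octahydronaphthalen-2(1H)-one | O=C1CC[C@]2(C)CC[C@@H](C(C)(C)O[Si](CC)(CC)CC)C[C@H]2C1 | intermediate
15 | (2R,4a'S,7'R,8a'S)-4a'-methyl-7'-{2-[(triethylsilyl)oxy]propan-2-yl}octahydro-1'H-spiro[oxirane-2,2'-naphthalene] | C1O[C@@]12CC[C@]3(C)CC[C@@H](C(C)(C)O[Si](CC)(CC)CC)C[C@H]3C2 | intermediate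
16 | (2R,4aS,7R,8aS)-2,4a-dimethyl-7-{2-[(triethylsilyl)oxy]propan-2-yl}decahydronaphthalen-2-ol | O[C@]1(C)CC[C@]2(C)CC[C@@H](C(C)(C)O[Si](CC)(CC)CC)C[C@H]2C1 | intermediate
17 | 2-bromo-4-chloro-1-iodobenzene | Clc1ccc(I)c(Br)c1 | starting material
18 | 1,3,5-trimethoxybenzene | COc1cc(OC)cc(OC)c1 | starting material
19 | 2-bromo-4-chloro-1-[hydroxy(tosyloxy)iodo]benzene | Cc1ccc(cc1)S(=O)(=O)OI(O)c1ccc(Cl)cc1Br | intermediate
20 | (2-bromo-4-chlorophenyl)(2,4,6-trimethoxyphenyl)iodonium 4-methylbenzenesulfonate | COc1cc(OC)c([I+]c2ccc(Cl)cc2Br)c(OC)c1.Cc1ccc(cc1)S(=O)(=O)[O-] | intermediate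
21 | 2-bromo-4-chloro-1-{[(2R,4aS,7R,8aS)-2,4a-dimethyl-7-{2-[(triethylsilyl)oxy]propan-2-yl}decahydronaphthalen-2-yl]oxy}benzene | Clc1ccc(O[C@]2(C)CC[C@]3(C)CC[C@@H](C(C)(C)O[Si](CC)(CC)CC)C[C@H]3C2)c(Br)c1 | intermediate
22 | 2-allyl-4-bromophenol | C=CCc1cc(Br)ccc1O | starting material
23 | 2-allyl-4-(4,4,5,5-tetramethyl-1,3,2-dioxaborolan-2-yl)phenol | C=CCc1cc(B2OC(C)(C)C(C)(C)O2)ccc1O | intermediate
24 | 3-allyl-5'-chloro-2'-{[(2R,4aS,7R,8aS)-2,4a-dimethyl-7-{2-[(triethylsilyl)oxy]propan-2-yl}decahydronaphthalen-2-yl]oxy}-[1,1'-biphenyl]-4-ol | Clc1ccc(O[C@]2(C)CC[C@]3(C)CC[C@@H](C(C)(C)O[Si](CC)(CC)CC)C[C@H]3C2)c(-c2ccc(O)c(CC=C)c2)c1 | intermediate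
25 | 3,5'-diallyl-2'-{[(2R,4aS,7R,8aS)-2,4a-dimethyl-7-{2-[(triethylsilyl)oxy]propan-2-yl}decahydronaphthalen-2-yl]oxy}-[1,1'-biphenyl]-4-ol | C=CCc1ccc(O[C@]2(C)CC[C@]3(C)CC[C@@H](C(C)(C)O[Si](CC)(CC)CC)C[C@H]3C2)c(-c2ccc(O)c(CC=C)c2)c1 | intermediate
26 | 3,5'-diallyl-2'-{[(2R,4aS,7R,8aS)-7-(2-hydroxypropan-2-yl)-2,4a-dimethyldecahydronaphthalen-2-yl]oxy}-[1,1'-biphenyl]-4-ol | C=CCc1ccc(O[C@]2(C)CC[C@]3(C)CC[C@@H](C(C)(C)O)C[C@H]3C2)c(-c2ccc(O)c(CC=C)c2)c1 | target

## Step count and least certain steps

Total: 17 steps. Longest linear sequence: 14 steps (1, 3, 4, 5, 6, 7, 8, 9, 10, 11, 13, 15, 16, 17). Steps 2, 12 and 14 prepare the diene, the iodonium salt and the boronate.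

**Step 6 (key step).** The C11 cation may lose a proton instead of taking up water, leaving isopropenyl or isopropylidene products. The product diol may also be tied up as an acetal with unreacted aldehyde, and the C3 ketone may undergo acid-catalysed aldol addition to the C8 aldehyde if the ring closure is slow in the organic co-solvent. The fallback separates C–C bond formation from hydration. Setting out from 9, the enol ether is hydrolysed under mild conditions (oxalic acid on wet silica gel, CH2Cl2, 0 °C) and the aldehyde 10 is isolated. A carbonyl-ene closure promoted by Me2AlCl (CH2Cl2, −78 °C), the reaction type that turns citronellal into isopulegol, should then give (4aR,6S,7R,8aS)-6-hydroxy-4a-methyl-7-(prop-1-en-2-yl)octahydronaphthalen-2(1H)-one F1 through the same chair. Markovnikov hydration of its isopropenyl group by the Mukaiyama method (Co(acac)2, PhSiH3, O2, i-PrOH) returns to the route at 11.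

**Step 3.** The trisubstituted enal may react too slowly with the diene at the low temperatures where the catalyst discriminates the faces. Facial selectivity may then be incomplete, or the acidic catalyst may strip the silyl group from 6 or from the adduct. The fallback gives up catalyst control. Setting out from 4 and 6, the cycloaddition is run with achiral Me2AlCl (CH2Cl2, −78 → −20 °C), which should give the same trans adduct as a racemate, that is 7 together with its mirror image (1R,6R)-1-methyl-6-(3-methylbut-2-en-1-yl)-4-(triisopropylsilyloxy)cyclohex-3-ene-1-carbaldehyde F2. The two are separated by preparative chromatography on a chiral stationary phase, and 7 rejoins the route at step 4.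

**Step 13.** The hindered axial tertiary alkoxide may act as a base toward the iodonium salt, leading to aryne formation or decomposition, instead of attacking iodine, or ligand coupling may transfer the wrong aryl group. The fallback builds the same ether by nucleophilic aromatic substitution. Setting out from 16, its potassium alkoxide (KN(SiMe3)2, THF, 0 °C) displaces fluoride from 4-chloro-1-fluoro-2-nitrobenzene to give 4-chloro-1-{[(2R,4aS,7R,8aS)-2,4a-dimethyl-7-{2-[(triethylsilyl)oxy]propan-2-yl}decahydronaphthalen-2-yl]oxy}-2-nitrobenzene F3. Reduction (Fe, NH4Cl, EtOH/H2O, 70 °C) gives 5-chloro-2-{[(2R,4aS,7R,8aS)-2,4a-dimethyl-7-{2-[(triethylsilyl)oxy]propan-2-yl}decahydronaphthalen-2-yl]oxy}aniline F4. Sandmeyer bromination (t-BuONO, CuBr2, MeCN, 0 °C → rt) returns to the route at 21.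

**Step 16.** Oxidative addition at the electron-rich C–Cl bond may be slow. At the temperature then needed, protodeboronation of the allylboronate and palladium hydride mediated migration of the allyl double bonds into conjugation become likely. The fallback exchanges the roles of the two halogens, so that the allyl group enters at a bromide under mild conditions.
- Setting out from 16, arylation as in step 13 with (4-bromo-2-chlorophenyl)(2,4,6-trimethoxyphenyl)iodonium 4-methylbenzenesulfonate F5 (made as in step 12 from 4-bromo-2-chloro-1-iodobenzene and 18) gives 4-bromo-2-chloro-1-{[(2R,4aS,7R,8aS)-2,4a-dimethyl-7-{2-[(triethylsilyl)oxy]propan-2-yl}decahydronaphthalen-2-yl]oxy}benzene F6.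
- Stille coupling at C–Br with allylSnBu3 (Pd(PPh3)4, toluene, 90 °C) gives 4-allyl-2-chloro-1-{[(2R,4aS,7R,8aS)-2,4a-dimethyl-7-{2-[(triethylsilyl)oxy]propan-2-yl}decahydronaphthalen-2-yl]oxy}benzene F7.
- Suzuki coupling of the ortho chloride with 23 (Pd(OAc)2, 2-dicyclohexylphosphino-2',6'-dimethoxybiphenyl, K3PO4, toluene/H2O, 90 °C) returns to the route at 25.

**Step 1.** The β,γ-unsaturated aldehyde 3 or the skipped dienal 4 may move its double bond into conjugation during the slow reaction with the formyl-stabilised ylide, and 4 may react a second time with the ylide. The fallback uses a more reactive ylide and adjusts the oxidation level afterwards. Setting out from 1, the oxidation is run as before and 3 is trapped at room temperature with ethyl 2-(triphenylphosphoranylidene)propanoate to give ethyl (E)-2,6-dimethylhepta-2,5-dienoate F8. Reduction with i-Bu2AlH (CH2Cl2, −78 °C) gives (E)-2,6-dimethylhepta-2,5-dien-1-ol F9, and oxidation with MnO2 (CH2Cl2, rt) returns to the route at 4.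

## Further compounds

F1 | step 6 | (4aR,6S,7R,8aS)-6-hydroxy-4a-methyl-7-(prop-1-en-2-yl)octahydronaphthalen-2(1H)-one | O=C1CC[C@]2(C)C[C@H](O)[C@@H](C(C)=C)C[C@H]2C1
F2 | step 3 | (1R,6R)-1-methyl-6-(3-methylbut-2-en-1-yl)-4-(triisopropylsilyloxy)cyclohex-3-ene-1-carbaldehyde | CC(C)[Si](C(C)C)(C(C)C)OC1=CC[C@@](C)(C=O)[C@H](CC=C(C)C)C1
F3 | step 13 | 4-chloro-1-{[(2R,4aS,7R,8aS)-2,4a-dimethyl-7-{2-[(triethylsilyl)oxy]propan-2-yl}decahydronaphthalen-2-yl]oxy}-2-nitrobenzene | [O-][N+](=O)c1cc(Cl)ccc1O[C@]1(C)CC[C@]2(C)CC[C@@H](C(C)(C)O[Si](CC)(CC)CC)C[C@H]2C1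
F4 | step 13 | 5-chloro-2-{[(2R,4aS,7R,8aS)-2,4a-dimethyl-7-{2-[(triethylsilyl)oxy]propan-2-yl}decahydronaphthalen-2-yl]oxy}aniline | Nc1cc(Cl)ccc1O[C@]1(C)CC[C@]2(C)CC[C@@H](C(C)(C)O[Si](CC)(CC)CC)C[C@H]2C1
F5 | step 16 | (4-bromo-2-chlorophenyl)(2,4,6-trimethoxyphenyl)iodonium 4-methylbenzenesulfonate | COc1cc(OC)c([I+]c2ccc(Br)cc2Cl)c(OC)c1.Cc1ccc(cc1)S(=O)(=O)[O-]
F6 | step 16 | 4-bromo-2-chloro-1-{[(2R,4aS,7R,8aS)-2,4a-dimethyl-7-{2-[(triethylsilyl)oxy]propan-2-yl}decahydronaphthalen-2-yl]oxy}benzene | Brc1ccc(O[C@]2(C)CC[C@]3(C)CC[C@@H](C(C)(C)O[Si](CC)(CC)CC)C[C@H]3C2)c(Cl)c1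
F7 | step 16 | 4-allyl-2-chloro-1-{[(2R,4aS,7R,8aS)-2,4a-dimethyl-7-{2-[(triethylsilyl)oxy]propan-2-yl}decahydronaphthalen-2-yl]oxy}benzene | C=CCc1ccc(O[C@]2(C)CC[C@]3(C)CC[C@@H](C(C)(C)O[Si](CC)(CC)CC)C[C@H]3C2)c(Cl)c1
F8 | step 1 | ethyl (E)-2,6-dimethylhepta-2,5-dienoate | CCOC(=O)/C(C)=C/CC=C(C)C
F9 | step 1 | (E)-2,6-dimethylhepta-2,5-dien-1-ol | OC/C(C)=C/CC=C(C)C
A1 | alternative 1 | cross-conjugated 10-methyl-1,4-dien-3-one bicycle with the silylated C7 side chain | O=C2C=C[C@]3(C)CC[C@@H](C(C)(C)O[Si](C)(C)C(C)(C)C)CC3=C2
A2 | alternative 2 | trans-decalin 9-ketone 7-methyl ester with the C3 ketone as its ethylene ketal | C12(OCCO1)CC[C@]3(C)C(=O)C[C@@H](C(=O)OC)C[C@H]3C2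
A3 | alternative 3 | C5=C6 octalin tertiary 2-bromo-4-chlorophenyl ether with the silylated C7 side chain | Clc1ccc(O[C@]2(C)CC[C@]3(C)CC[C@@H](C(C)(C)O[Si](C)(C)C(C)(C)C)C=C3C2)c(Br)c1
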